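**Retrosynthetic overview**
1. Target 21 comes from hydroxy lactone 18 by ester adjustments only: acetate at O‑1, and silyl ether to methacrylate at O‑14.
2. The γ‑lactone of 18 (third ring, formed last) comes from ring‑contracting translactonisation of the bridged ten‑membered acrylate lactone 16, once O‑8 is freed.
3. 16 comes from methylenation (C13) of the α‑keto lactone 15.
4. 15 comes from a type 2 intramolecular Diels–Alder reaction of 14. The cyclohexene and the ten‑membered bridge form together, the diene's own side chain is the tether, and C6, C7 and C8 are set here.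
5. 14 comes from enal 8 [(S)‑citronellal imine + silyloxyacetone], oxalyl chloride (C11, C12) and tert‑butyl vinyl ether (C7, C8).

Assumption: eudesmane‑type numbering is used (C4 is the side‑chain stereocentre, C5=C10 the ring alkene, C6 carries OAc, C7/C8 are the ring fusion, C9 is the ring CH2, C11–C13 the lactone carbons, C14 the CH2O). (S)‑Citronellal of ≥98 % ee is used. The E/Z mixtures of 8–13 do not matter, because the C5=C10 geometry is erased in 14.

**Step 1**
Reactants: 1 hydroxyacetone
Product: 2 1-[(tert-butyldiphenylsilyl)oxy]propan-2-one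
Conditions: TBDPSCl, imidazole, CH2Cl2, 0 °C to rt
Reagents that add atoms: tert-butyl(chloro)diphenylsilane CC(C)(C)[Si](Cl)(c1ccccc1)c1ccccc1
Why: O‑silylation gives an acid‑ and base‑robust mask for the future C14 hydroxyl that lasts until step 11.

**Step 2**
Reactants: 3 (S)-citronellal
Product: 4 (1E,3S)-N-cyclohexyl-3,7-dimethyloct-6-en-1-imine
Conditions: cyclohexylamine, 4 Å MS, Et2O, 0 °C to rt
Reagents that add atoms: cyclohexylamine NC1CCCCC1
Why: Imine condensation prepares the aldehyde for a directed aldol reaction and does not touch C4.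

**Step 3**
Reactants: 4 imine; 2 silyloxyacetone
Product: 8 4-[(tert-butyldiphenylsilyl)oxy]-3-methyl-2-[(2S)-6-methylhept-5-en-2-yl]but-2-enal (E/Z mixture), via lithium aza-enolate 5 (not isolated), via lithium aldolate 6 (not isolated), via hydroxy aldehyde 7 (not isolated)
Conditions: LDA, THF, −78 to 0 °C; 2, −78 °C; then aq. oxalic acid, THF, 60 °C
Reagents that add atoms: water O
Why: In this Wittig directed aldol condensation the metallated aldimine can act only as the nucleophile, adds to the activated α‑silyloxy ketone, and hydrolysis with loss of the tertiary hydroxyl gives the conjugated tetrasubstituted enal, while C4 is β to the anion and is not epimerised.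

**Step 4**
Reactants: 8 enal
Product: 11 4-[(tert-butyldiphenylsilyl)oxy]-2-[(2S)-5-hydroxypentan-2-yl]-3-methylbut-2-enal, via ozonide 9 (not isolated), via dialdehyde 10 (not isolated)
Conditions: O3, CH2Cl2, −78 °C (Sudan III end point); Me2S; then NaBH(OAc)3, cat. AcOH, 0 °C to rt
Reagents that add atoms: ozone [O-][O+]=O
Why: Ozonolysis takes the electron‑rich trisubstituted alkene in preference to the hindered, electron‑poor enal alkene, and triacetoxyborohydride then reduces only the unhindered saturated aldehyde.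

**Step 5**
Reactants: 11 hydroxy enal
Product: 13 (4S)-5-formyl-4,6-dimethyl-7-[(tert-butyldiphenylsilyl)oxy]hept-5-en-1-yl (3E)-4-tert-butoxy-2-oxobut-3-enoate, via chlorooxoacetate 12 (not isolated)
Conditions: (COCl)2 (excess), CH2Cl2, 0 °C, evaporate; tert-butyl vinyl ether, pyridine, CH2Cl2, −20 °C to rt
Reagents that add atoms: oxalyl chloride O=C(Cl)C(=O)Cl; tert-butyl vinyl ether C=COC(C)(C)C
Why: O‑acylation followed by Effenberger–Tietze C‑acylation of the enol ether (addition, then base‑induced loss of HCl) gives the E‑configured β‑alkoxy α‑keto enoate that carries C12, C11, C7 and C8.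

**Step 6**
Reactants: 13 keto enoate
Product: 14 (4S)-5-[(E)-acetoxymethylidene]-4-methyl-6-{[(tert-butyldiphenylsilyl)oxy]methyl}hept-6-en-1-yl (3E)-4-tert-butoxy-2-oxobut-3-enoate
Conditions: Ac2O, Et3N, DMAP (0.1 equiv), BHT, THF, 50 °C
Reagents that add atoms: acetic anhydride CC(=O)OC(C)=O
Why: Dienol acetate formation removes a γ‑proton from the methyl group (the α‑oxygenated CH2 is less acidic and more hindered), and the 1E isomer is favoured because the acetoxy group then faces only the C4–H bond and not the fully substituted C10.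

**Step 7**
Reactants: 14 dienyl acetate
Product: 15 (1S,8S,12R,13S)-12-tert-butoxy-10-{[(tert-butyldiphenylsilyl)oxy]methyl}-8-methyl-2,3-dioxo-4-oxabicyclo[7.3.1]tridec-9-en-13-yl acetate
Conditions: Eu(fod)3 (0.2 equiv), BHT, PhMe (1 mM, slow addition), 90 °C
Reagents that add atoms: none
Why: Proposed new method: this is a type 2 intramolecular Diels–Alder reaction (Shea) that uses the diene's own C4–C1 chain as the tether, the closest precedent being Lewis‑acid‑promoted type 2 closures to bicyclo[5.3.1] enones; the chelated α‑keto ester lowers the LUMO, C9 bonds to the β‑carbon C8 and C6 to C7 (the electronic and tether preferences agree, and any hetero‑Diels–Alder adduct is an allyl vinyl ether that funnels to 15 by Claisen rearrangement), the E‑alkene sets C7/C8 trans, the endo keto group sets C6‑OAc cis to C11, and A(1,3) strain with the cis acetoxy group holds C4–H in the diene plane so that the tether reaches only the face that gives 6S,7S,8R from (4S).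

**Step 8**
Reactants: 15 α-keto lactone
Product: 16 (1S,8S,12R,13S)-12-tert-butoxy-10-{[(tert-butyldiphenylsilyl)oxy]methyl}-8-methyl-2-methylidene-3-oxo-4-oxabicyclo[7.3.1]tridec-9-en-13-yl acetate
Conditions: Zn, CH2Br2, TiCl4 (pre-aged Lombardo reagent), CH2Cl2/THF, 0 °C
Reagents that add atoms: dibromomethane BrCBr
Why: The non‑basic Takai–Oshima–Lombardo methylenation attacks only the highly electrophilic ketone, leaves the esters alone, and avoids E1cB loss of the two β‑oxygen substituents and epimerisation at C7.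

**Step 9**
Reactants: 16 methylidene macrolactone
Product: 18 (3aS,4S,7aR)-6-{[(tert-butyldiphenylsilyl)oxy]methyl}-5-[(2S)-5-hydroxypentan-2-yl]-3-methylidene-2-oxo-2,3,3a,4,7,7a-hexahydro-1-benzofuran-4-yl acetate, via hydroxy macrolactone 17 (not isolated)
Conditions: TFA/CH2Cl2 1:9, 0 °C; concentrate; PPTS (cat.), PhH, 50 °C
Reagents that add atoms: none
Why: E1 acidolysis of the tert‑butyl ether frees O‑8, which attacks C12 in a ring‑contracting translactonisation driven by release of medium‑ring strain, and because the C8–O bond is never broken the trans ring fusion set in step 7 is kept.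

**Step 10**
Reactants: 18 hydroxy lactone
Product: 19 (4S)-4-[(3aS,4S,7aR)-4-acetoxy-6-{[(tert-butyldiphenylsilyl)oxy]methyl}-3-methylidene-2-oxo-2,3,3a,4,7,7a-hexahydro-1-benzofuran-5-yl]pentyl acetate
Conditions: Ac2O, pyridine, CH2Cl2, 0 °C
Reagents that add atoms: acetic anhydride CC(=O)OC(C)=O
Why: Acetylation works cleanly because the only free hydroxyl is the primary C1–OH.

**Step 11**
Reactants: 19 silyl ether
Product: 20 (4S)-4-[(3aS,4S,7aR)-4-acetoxy-6-(hydroxymethyl)-3-methylidene-2-oxo-2,3,3a,4,7,7a-hexahydro-1-benzofuran-5-yl]pentyl acetate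
Conditions: HF·pyridine, THF/pyridine, 0 °C to rt
Reagents that add atoms: none
Why: Buffered fluoride desilylation is non‑basic, so the acetates and the α‑methylene lactone survive.

**Step 12**
Reactants: 20 allylic alcohol
Product: 21 [(3aS,4S,7aR)-4-acetoxy-5-[(2S)-5-acetoxypentan-2-yl]-3-methylidene-2-oxo-2,3,3a,4,7,7a-hexahydro-1-benzofuran-6-yl]methyl 2-methylprop-2-enoate (target)
Conditions: methacryloyl chloride, Et3N, DMAP (cat.), BHT, CH2Cl2, −20 °C
Reagents that add atoms: methacryloyl chloride C=C(C)C(=O)Cl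
Why: Esterification of the primary allylic alcohol with the acid chloride completes the target without touching any stereocentre.

**Compound list**
1 | hydroxyacetone | CC(=O)CO | starting material
2 | 1-[(tert-butyldiphenylsilyl)oxy]propan-2-one | CC(=O)CO[Si](c1ccccc1)(c1ccccc1)C(C)(C)C | intermediate
3 | (S)-citronellal | O=CC[C@@H](C)CCC=C(C)C | starting material
4 | N-cyclohexyl aldimine of 3 | C1CCCCC1/N=C/C[C@@H](C)CCC=C(C)C | intermediate
5 | lithium aza-enolate | [Li]N(C1CCCCC1)C=C[C@@H](C)CCC=C(C)C | intermediate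
6 | lithium aldolate (β-oxido imine, diastereomer mixture) | [Li]OC(C)(CO[Si](c1ccccc1)(c1ccccc1)C(C)(C)C)C(C=NC1CCCCC1)[C@@H](C)CCC=C(C)C | intermediate
7 | β-hydroxy aldehyde (diastereomer mixture) | O=CC(C(C)(O)CO[Si](c1ccccc1)(c1ccccc1)C(C)(C)C)[C@@H](C)CCC=C(C)C | intermediate
8 | tetrasubstituted enal (E/Z) | O=CC(=C(C)CO[Si](c1ccccc1)(c1ccccc1)C(C)(C)C)[C@@H](C)CCC=C(C)C | intermediate
9 | ozonide | O=CC(=C(C)CO[Si](c1ccccc1)(c1ccccc1)C(C)(C)C)[C@@H](C)CCC1OOC(C)(C)O1 | intermediate
10 | dialdehyde | O=CC(=C(C)CO[Si](c1ccccc1)(c1ccccc1)C(C)(C)C)[C@@H](C)CCC=O | intermediate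
11 | hydroxy enal | O=CC(=C(C)CO[Si](c1ccccc1)(c1ccccc1)C(C)(C)C)[C@@H](C)CCCO | intermediate
12 | chlorooxoacetate | O=CC(=C(C)CO[Si](c1ccccc1)(c1ccccc1)C(C)(C)C)[C@@H](C)CCCOC(=O)C(=O)Cl | intermediate
13 | β-tert-butoxy α-keto enoate | O=CC(=C(C)CO[Si](c1ccccc1)(c1ccccc1)C(C)(C)C)[C@@H](C)CCCOC(=O)C(=O)/C=C/OC(C)(C)C | intermediate
14 | (1E)-dienyl acetate | CC(=O)O/C=C(/C(=C)CO[Si](c1ccccc1)(c1ccccc1)C(C)(C)C)[C@@H](C)CCCOC(=O)C(=O)/C=C/OC(C)(C)C | intermediate
15 | bridged α-keto lactone | CC(C)(C)[Si](c1ccccc1)(c1ccccc1)OCC1=C2[C@@H](C)CCCOC(=O)C(=O)[C@@H]([C@H](OC(C)(C)C)C1)[C@@H]2OC(C)=O | intermediate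
16 | bridged methylidene lactone | CC(C)(C)[Si](c1ccccc1)(c1ccccc1)OCC1=C2[C@@H](C)CCCOC(=O)C(=C)[C@@H]([C@H](OC(C)(C)C)C1)[C@@H]2OC(C)=O | intermediate
17 | hydroxy macrolactone | CC(C)(C)[Si](c1ccccc1)(c1ccccc1)OCC1=C2[C@@H](C)CCCOC(=O)C(=C)[C@@H]([C@H](O)C1)[C@@H]2OC(C)=O | intermediate
18 | hydroxy γ-lactone | CC(C)(C)[Si](c1ccccc1)(c1ccccc1)OCC1=C([C@@H](C)CCCO)[C@@H](OC(C)=O)[C@H]2C(=C)C(=O)O[C@@H]2C1 | intermediate
19 | diacetate silyl ether | CC(C)(C)[Si](c1ccccc1)(c1ccccc1)OCC1=C([C@@H](C)CCCOC(C)=O)[C@@H](OC(C)=O)[C@H]2C(=C)C(=O)O[C@@H]2C1 | intermediate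
20 | allylic alcohol | OCC1=C([C@@H](C)CCCOC(C)=O)[C@@H](OC(C)=O)[C@H]2C(=C)C(=O)O[C@@H]2C1 | intermediate
21 | CNP0157277.1 | C=C(C)C(=O)OCC1=C([C@@H](C)CCCOC(C)=O)[C@@H](OC(C)=O)[C@H]2C(=C)C(=O)O[C@@H]2C1 | target

**Totals:** 12 steps in all. The longest linear sequence is 11 steps (steps 2–12, from (S)-citronellal).

**Steps most likely to fail**

Step 7. The effective molarity for closing a ten‑membered bridge is low, the push–pull dienophile is sluggish, and the A(1,3) facial model is not proven. The fallback sets out from 11 and returns at 19. Compound 11 is acetylated and dienolised in one pot (excess Ac2O, Et3N, DMAP) to the dienyl diacetate F1. Methyl chlorooxoacetate and tert‑butyl vinyl ether give methyl (E)-4-tert-butoxy-2-oxobut-3-enoate F2. The two are joined in an intermolecular, catalyst‑controlled Diels–Alder reaction (Cu(II)–(S,S)-t-Bu-box, two‑point binding of the keto ester) to the keto ester adduct F3. Lombardo methylenation gives the acrylate F4. TFA then removes the tert‑butyl group and closes the γ‑lactone with loss of methanol to give 19.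

Step 3. Retro‑aldol cleavage, or dehydration towards the β,γ‑isomer, may compete. The fallback sets out from 4 and returns at 8, and replaces the aldol/dehydration by a Peterson olefination. Compound 4 is metallated and silylated (LDA, TMSCl) to the α-silyl aldimine F5. A second metallation (s‑BuLi) and addition to 2 gives, after spontaneous loss of silanolate, the unsaturated aldimine F6. Hydrolysis at pH 4.5 gives 8.

Step 9. The allylic acetate is acid‑labile, and the transannular acyl transfer may be slow. The fallback sets out from 16 and returns at 18. The macrolactone is first opened with Me3SnOH (1,2‑dichloroethane, 70 °C) to the seco hydroxy acid F7. This freely rotating acid lactonises onto O‑8 as soon as brief TFA treatment removes the tert‑butyl group, which gives 18.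

**Further compounds**
F1 | step 7 | dienyl diacetate | CC(=O)O/C=C(/C(=C)CO[Si](c1ccccc1)(c1ccccc1)C(C)(C)C)[C@@H](C)CCCOC(C)=O
F2 | step 7 | methyl (E)-4-tert-butoxy-2-oxobut-3-enoate | COC(=O)C(=O)/C=C/OC(C)(C)C
F3 | step 7 | keto ester adduct | CC(C)(C)[Si](c1ccccc1)(c1ccccc1)OCC1=C([C@@H](C)CCCOC(C)=O)[C@@H](OC(C)=O)[C@@H](C(=O)C(=O)OC)[C@H](OC(C)(C)C)C1
F4 | step 7 | acrylate | CC(C)(C)[Si](c1ccccc1)(c1ccccc1)OCC1=C([C@@H](C)CCCOC(C)=O)[C@@H](OC(C)=O)[C@@H](C(=C)C(=O)OC)[C@H](OC(C)(C)C)C1
F5 | step 3 | α-silyl aldimine | C[Si](C)(C)C(/C=N/C1CCCCC1)[C@@H](C)CCC=C(C)C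
F6 | step 3 | unsaturated aldimine | C1CCCCC1/N=C/C(=C(C)CO[Si](c2ccccc2)(c2ccccc2)C(C)(C)C)[C@@H](C)CCC=C(C)C
F7 | step 9 | seco hydroxy acid | CC(C)(C)[Si](c1ccccc1)(c1ccccc1)OCC1=C([C@@H](C)CCCO)[C@@H](OC(C)=O)[C@@H](C(=C)C(=O)O)[C@H](OC(C)(C)C)C1
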